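The data are calculated with made-up constants; scatter was added.

Reckon the main step first and ask where it ends.

| setting | alpha | gamma | beta |
|---|---|---|---|
| substrate | 0.500 M | 0.500 M | 0.300 M |
| partner | 0.400 M | 0.400 M | 0.200 M |
| free catalyst | 0.0500 M | 0.0500 M | 0.0500 M |
| product |  | 0.250 M |  |
| time |  |  | 240 h |

| run | time / h | [substrate] / M |
|---|---|---|
| alpha run | 9.6 | 0.485 |
| alpha run | 21 | 0.463 |
| alpha run | 48 | 0.417 |
| alpha run | 110 | 0.354 |
| alpha run | 240 | 0.268 |
| gamma run | 9.6 | 0.479 |
| gamma run | 21 | 0.464 |
| gamma run | 48 | 0.422 |
| gamma run | 110 | 0.352 |
| gamma run | 240 | 0.265 |

(readings scatter by 0.003 M)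

- Overall: substrate + partner -> product, with free catalyst as catalyst.
- Constant volume, constant temperature.
- What is held in complexes is read along with the free species.
- "The second partner" is partner.

- substrate in the beta run at 240 h, as a share of the substrate charged

Substrate and partner turn over one for one, so the excess, c(substrate) − c(partner), stays constant. Partner is the limiting reagent, so beta's charge allows substrate down to 0.100 M, or 33.3% of the charge. With a rate proportional to c(substrate)·c(partner) at constant catalyst, the logarithm of c(substrate)/c(partner) climbs steadily, with a slope of rate constant times excess. Alpha's last reading, 0.268 M at 240 h, leaves partner at 0.168 M. That gives a ratio gain of 1.28, the factor by which c(substrate)/c(partner) has risen above its charged value. Beta has alpha's excess, 0.100 M, the same free catalyst and the same 240 h, so under this step its ratio gains the same factor. Since c(substrate) equals excess × ratio/(ratio − 1), beta's substrate stands at 69.8% of its charge.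

Now add the product. Gamma, charged with 0.250 M of it, reads a gain of 1.28, which puts beta at 69.3%. A scatter of 0.003 M on one reading moves the gain by 0.00850. The two gains differ by 0.00866, less than 0.0170, and a shift of that 0.0170 either way spans 68.8% to 70.8%.

The forecast says 70%, within 66% to 73%, on the ground that “it should behave like alpha joined at a later point”. The reckoning here, made from alpha's last reading, gives 69.8% and differs from the forecast by 0.20 percentage points.

The beta flask gives 68.5%. The rate of gamma over that of alpha, at equal product made, is 1.0.

    free catalyst + partner ⇌ catalyst-reagent complex, settled at all times (0.4160 L mol⁻¹)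
    catalyst-reagent complex + substrate → product + free catalyst (0.7884 L mol⁻¹ h⁻¹)
    free catalyst + impurity → spent catalyst

Beta's ratio gain, worked from that result, comes to 1.30, above alpha's 1.28. In the gamma run, product made at half of the substrate charged means a gain of 1.33, which alpha's gain, extended along the straight logarithm, places at 283 h, while the gamma run reaches it at 274 h.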